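**Plan**

- Retrosynthesis: the C8 prenyl group is cut first (aromatic Claisen from a 7-O-(1,1-dimethylallyl) ether), then the furan C2–O2' bond (oxidative closure of a 2'-hydroxyisoflavone), then the C3–C1' bond (Suzuki–Miyaura coupling of a ring A 3-iodochromone with a ring B chromenyl boronate), then chromone C2 (enaminone). Last, the ring A dihydropyran is cut at C6–CH2 and CH2–CMe2, leaving an aryloxy-isobutyric acid and a two-carbon alkene.
- Enabling feature: in ring A, C6 is the only hydrogen-bearing carbon ortho to O5 and lies between O5 and O7, and the carbon on O5 is a gem-dimethyl, α-oxygen centre. A radical made there by decarboxylation can take up a vinyl unit and close on C6 in a radical (4+2) annulation, so the 5-O/6-C regiochemistry of the dihydropyran is fixed by the tether.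
- Forward order: ring A dihydropyran on the acetophenone, then the pyranone; the ring B 2H-pyran is made separately (propargyl ether Claisen/electrocyclisation); then the C3–C1' bond, the furan ring, the prenyl group and the last deprotection.
- Stereochemistry: the target has no stereocentre. The only stereocentre on the way (the boron-bearing carbon from the annulation) is racemic and is erased in the next step. The prenyl double bond position follows from the [3,3] transposition of the 1,1-dimethylallyl ether.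

Key step: step 4

Assumption: tert-butyl 2-methylbut-3-en-2-yl carbonate is taken as a purchasable reagent (otherwise one step from 2-methylbut-3-en-2-ol and Boc2O).

**Route**

Step 1
Reactants: 1 2,4,6-trihydroxyacetophenone
Product: 2 1-[2,6-dihydroxy-4-(methoxymethoxy)phenyl]ethan-1-one
Conditions: MOMCl (1.05 equiv), iPr2NEt, THF, 0 °C
Reagents that add atoms: chloromethyl methyl ether, COCCl
Why: the 4-OH is the only hydroxyl not hydrogen-bonded to the acetyl carbonyl and is the most acidic, so a Williamson-type O-alkylation with one equivalent of MOMCl should select it.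

Step 2
Reactants: 2 1-[2,6-dihydroxy-4-(methoxymethoxy)phenyl]ethan-1-one; 3 ethyl 2-bromo-2-methylpropanoate
Product: 4 ethyl 2-[2-acetyl-3-hydroxy-5-(methoxymethoxy)phenoxy]-2-methylpropanoate
Conditions: Cs2CO3, DMF, 60 °C
Reagents that add atoms: none
Why: phenoxide O-alkylation with an α-bromoisobutyrate (the fibrate-type ether synthesis) should stop at the mono-ether because the two ortho hydroxyls are equivalent and the remaining one is chelated to the carbonyl and deactivated.

Step 3
Reactants: 4 ethyl 2-[2-acetyl-3-hydroxy-5-(methoxymethoxy)phenoxy]-2-methylpropanoate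
Product: 5 2-[2-acetyl-3-hydroxy-5-(methoxymethoxy)phenoxy]-2-methylpropanoic acid
Conditions: LiOH·H2O, THF/MeOH/H2O, 40 °C; then cold 1 M HCl to pH 4
Reagents that add atoms: lithium hydroxide, [Li+].[OH-]
Why: ester saponification should proceed without touching the MOM ether or the aryl methyl ketone, and the mild cold acidification keeps the acetal intact.

Step 4
Reactants: 5 2-[2-acetyl-3-hydroxy-5-(methoxymethoxy)phenoxy]-2-methylpropanoic acid; 6 4,4,5,5-tetramethyl-2-vinyl-1,3,2-dioxaborolane (vinylboronic acid pinacol ester)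
Product: 8 rac-1-[7-hydroxy-5-(methoxymethoxy)-2,2-dimethyl-4-(4,4,5,5-tetramethyl-1,3,2-dioxaborolan-2-yl)-3,4-dihydro-2H-chromen-8-yl]ethan-1-one, via N-acyloxyphthalimide ester 7 (not isolated)
Conditions: N-hydroxyphthalimide, DIC, DMAP (cat.), CH2Cl2, rt; then 6 (4 equiv), fac-Ir(ppy)3 (1 mol %), DMSO co-solvent, degassed, 450 nm LEDs, rt
Reagents that add atoms: N-hydroxyphthalimide, ON1C(=O)c2ccccc2C1=O (its atoms are in 7 only and leave again as phthalimide)
Why: Proposed new method: photoexcited fac-Ir(ppy)3 should reduce ester 7 by one electron, releasing CO2 and phthalimide anion and leaving the tertiary α-aryloxy radical ArO–C(CH3)2•, which as a nucleophilic radical adds to the unsubstituted terminus of vinyl boronate 6 (CMe2–CH2 bond); the resulting α-boryl radical then attacks the ring carbon between the tether oxygen and the OMOM group (CH–aryl bond), and the cyclohexadienyl radical is oxidised by tetravalent iridium and deprotonated by phthalimide anion, so the cycle is redox-neutral. The closest known reaction types are the photoredox decarboxylative radical (4+2) annulation of N-acyloxyphthalimides of 2-aryloxy carboxylic acids with acrylates or vinyl sulfones to chromans and the decarboxylative Giese addition of alkyl radicals to vinyl boronic esters; what is new is that an α-boryl radical closes onto the arene. The dihydropyran closes in the six-membered ortho mode, 6-exo-trig when counted on the aromatic C4a=C5 bond (chroman numbering of 8), while the five-membered ipso closure at the oxygen-bearing carbon is reversible and unproductive. The boron-bearing C4 is the only new stereocentre; nothing controls it, so 8 is racemic, and the centre is erased in step 5. The step needs regioselectivity for one ortho carbon and chemoselectivity against plain hydroalkylation: the other ortho carbon carries the acetyl group and cannot rearomatise, the attacked C–H carbon is activated by two flanking oxygens and a para hydroxyl, and the oxidative quenching cycle holds no strong reductant for the α-boryl radical.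

Step 5
Reactants: 8 rac-1-[7-hydroxy-5-(methoxymethoxy)-2,2-dimethyl-4-(4,4,5,5-tetramethyl-1,3,2-dioxaborolan-2-yl)-3,4-dihydro-2H-chromen-8-yl]ethan-1-one
Product: 9 1-[7-hydroxy-5-(methoxymethoxy)-2,2-dimethyl-3,4-dihydro-2H-chromen-8-yl]ethan-1-one
Conditions: Bu4NF·3H2O (3 equiv), toluene, 60 °C
Reagents that add atoms: none
Why: fluoride-promoted protodeboronation of a benzylic pinacol boronate (boronate complex, protonolysis of the C–B bond by the water of hydration) should remove the helper boron under conditions that leave the MOM ether and the ketone alone.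

Step 6
Reactants: 9 1-[7-hydroxy-5-(methoxymethoxy)-2,2-dimethyl-3,4-dihydro-2H-chromen-8-yl]ethan-1-one
Product: 10 (E)-3-(dimethylamino)-1-[7-hydroxy-5-(methoxymethoxy)-2,2-dimethyl-3,4-dihydro-2H-chromen-8-yl]prop-2-en-1-one
Conditions: DMF-DMA, toluene, 90 °C
Reagents that add atoms: N,N-dimethylformamide dimethyl acetal, COC(OC)N(C)C
Why: condensation of the methyl ketone with the amide acetal should give the (E)-enaminone, the standard precursor of 3-halochromones, while the chelated phenol stays free.

Step 7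
Reactants: 10 (E)-3-(dimethylamino)-1-[7-hydroxy-5-(methoxymethoxy)-2,2-dimethyl-3,4-dihydro-2H-chromen-8-yl]prop-2-en-1-one
Product: 11 9-iodo-5-(methoxymethoxy)-2,2-dimethyl-3,4-dihydro-2H,10H-pyrano[2,3-f]chromen-10-one (the 3-iodochromone of ring A: dihydropyran on O5/C6, OMOM at C7)
Conditions: I2, pyridine, CHCl3, rt
Reagents that add atoms: iodine, II
Why: iodination of the enaminone at its α-carbon, attack of the phenol on the iminium carbon and loss of dimethylamine (iodine-mediated enaminone cyclisation) should give the 3-iodochromone, with pyridine buffering the acid so that the MOM ether survives.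

Step 8
Reactants: 12 5-bromo-2,4-dihydroxybenzaldehyde
Product: 13 5-bromo-2-hydroxy-4-(methoxymethoxy)benzaldehyde
Conditions: MOMCl (1.1 equiv), iPr2NEt, CH2Cl2, 0 °C
Reagents that add atoms: chloromethyl methyl ether, COCCl
Why: the 4-OH (para to the aldehyde, ortho to bromine) is the more acidic and unchelated hydroxyl, so Williamson-type alkoxymethylation should occur there and leave the chelated 2-OH.

Step 9
Reactants: 13 5-bromo-2-hydroxy-4-(methoxymethoxy)benzaldehyde; 14 3-chloro-3-methylbut-1-yne
Product: 15 5-bromo-4-(methoxymethoxy)-2-[(2-methylbut-3-yn-2-yl)oxy]benzaldehyde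
Conditions: K2CO3, KI, copper iodide CuI (cat.), DMF, 60 °C
Reagents that add atoms: none
Why: copper-assisted propargylic substitution of the tertiary chloride by the phenoxide is the usual way to aryl 1,1-dimethylpropargyl ethers and should work on the chelated hydroxyl at this temperature, below the onset of rearrangement.

Step 10
Reactants: 15 5-bromo-4-(methoxymethoxy)-2-[(2-methylbut-3-yn-2-yl)oxy]benzaldehyde
Product: 17 5-bromo-4-(methoxymethoxy)-2-[(2-methylbut-3-yn-2-yl)oxy]phenol, via aryl formate 16 (not isolated)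
Conditions: mCPBA, NaHCO3, CH2Cl2, 0 °C to rt; then K2CO3 (cat.), MeOH, 0 °C
Reagents that add atoms: 3-chloroperoxybenzoic acid, OOC(=O)c1cccc(Cl)c1
Why: Baeyer–Villiger oxidation of the electron-rich ortho,para-dialkoxybenzaldehyde (Dakin-type) should proceed by aryl migration to the formate, which mild methanolysis cleaves to the phenol that becomes the 5'-oxygen; the alkyne is inert to the peracid.

Step 11
Reactants: 17 5-bromo-4-(methoxymethoxy)-2-[(2-methylbut-3-yn-2-yl)oxy]phenol
Product: 18 5-bromo-4-(methoxymethoxy)-2-[(2-methylbut-3-yn-2-yl)oxy]phenyl 2,2-dimethylpropanoate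
Conditions: PivCl, Et3N, DMAP (cat.), CH2Cl2, 0 °C to rt
Reagents that add atoms: pivaloyl chloride, CC(C)(C)C(Cl)=O
Why: O-acylation protects the future 5'-OH as a hindered, electron-withdrawing ester that should survive the coupling and the acid step and lowers the oxidation sensitivity of ring B in step 15.

Step 12
Reactants: 18 5-bromo-4-(methoxymethoxy)-2-[(2-methylbut-3-yn-2-yl)oxy]phenyl 2,2-dimethylpropanoate
Product: 19 6-bromo-5-(methoxymethoxy)-2,2-dimethyl-2H-chromen-8-yl 2,2-dimethylpropanoate
Conditions: o-xylene, 140 °C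
Reagents that add atoms: none
Why: the thermal aryl propargyl ether rearrangement (propargyl Claisen, enolisation, 1,5-hydrogen shift, oxa-6π electrocyclisation) can only use the single free ortho carbon, between the ether oxygen and the OMOM group, so the 2H-chromene should form with the required regiochemistry.

Step 13
Reactants: 19 6-bromo-5-(methoxymethoxy)-2,2-dimethyl-2H-chromen-8-yl 2,2-dimethylpropanoate; 11 9-iodo-5-(methoxymethoxy)-2,2-dimethyl-3,4-dihydro-2H,10H-pyrano[2,3-f]chromen-10-one
Product: 21 5-(methoxymethoxy)-6-[5-(methoxymethoxy)-2,2-dimethyl-10-oxo-3,4-dihydro-2H,10H-pyrano[2,3-f]chromen-9-yl]-2,2-dimethyl-2H-chromen-8-yl 2,2-dimethylpropanoate (isoflavone with 7-OMOM, 2'-OMOM, 5'-OPiv), via chromenyl pinacol boronate 20 (not isolated)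
Conditions: B2pin2, Pd(dppf)Cl2 (5 mol %), KOAc, 1,4-dioxane, 90 °C; then 11, K3PO4, H2O, 80 °C
Reagents that add atoms: bis(pinacolato)diboron, CC1(C)OB(OC1(C)C)B1OC(C)(C)C(C)(C)O1 (its boron is in 20 only)
Why: Miyaura borylation of the aryl bromide followed in the same flask by Suzuki–Miyaura coupling with the 3-iodochromone is the standard isoflavone construction and should tolerate the ortho OMOM group, the pivalate and the chromene.

Step 14
Reactants: 21 isoflavone with 7-OMOM, 2'-OMOM and 5'-OPiv
Product: 22 6-[5-hydroxy-2,2-dimethyl-10-oxo-3,4-dihydro-2H,10H-pyrano[2,3-f]chromen-9-yl]-5-hydroxy-2,2-dimethyl-2H-chromen-8-yl 2,2-dimethylpropanoate (7,2'-dihydroxyisoflavone, 5'-OPiv)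
Conditions: 3 M HCl (aq), MeOH/THF, 45 °C
Reagents that add atoms: none
Why: acid-catalysed acetal exchange should remove both MOM groups in one operation, while the aryl pivalate and the 2,2-dimethyl-2H-chromene withstand dilute methanolic acid.

Step 15
Reactants: 22 7,2'-dihydroxyisoflavone with 5'-OPiv
Product: 23 coumaronochromone with the furan closed between chromone C2 and the 2'-oxygen, 7-OH free, 5'-O-pivalate, ring A dihydropyran on O5/C6 and ring B 2,2-dimethylpyran on C3'/O4'
Conditions: DDQ (1.2 equiv), 1,4-dioxane, rt to 50 °C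
Reagents that add atoms: none
Why: oxidative cyclisation of a 2'-hydroxyisoflavone (oxa-Michael addition of the 2'-OH to C2, then hydride abstraction from the acetal C–H by DDQ and loss of the C3 proton) is the established entry to coumaronochromones, and the pivalate keeps ring B from being oxidised to a quinone.

Step 16
Reactants: 23 coumaronochromone with 7-OH and 5'-OPiv; 24 tert-butyl 2-methylbut-3-en-2-yl carbonate
Product: 25 the 7-O-(2-methylbut-3-en-2-yl) ether of 23
Conditions: Pd(PPh3)4 (5 mol %), THF, 0 °C to rt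
Reagents that add atoms: none
Why: Tsuji–Trost O-allylation of the acidic 7-OH by the 1,1-dimethyl-π-allyl palladium complex should give the branched tertiary ether under kinetic control, and the in situ tert-butoxide serves as the base.

Step 17
Reactants: 25 7-O-(2-methylbut-3-en-2-yl) ether
Product: 26 8-(3-methylbut-2-en-1-yl) coumaronochromone with 7-OH and 5'-O-pivalate
Conditions: toluene, 110 °C
Reagents that add atoms: none
Why: the aromatic Claisen rearrangement of the 1,1-dimethylallyl ether can only go to C8, because C6 is blocked by the dihydropyran, and the [3,3] transposition delivers the normal prenyl group before tautomerisation restores the 7-OH.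

Step 18
Reactants: 26 8-prenyl coumaronochromone 5'-O-pivalate
Product: 27 CNP0081330.0 (7,5'-dihydroxy-8-prenyl coumaronochromone with the 2,2-dimethyldihydropyran on O5/C6 and the 2,2-dimethylpyran on C3'/O4')
Conditions: K2CO3, MeOH/THF, 40 °C; then aq. NH4Cl
Reagents that add atoms: none
Why: base-catalysed methanolysis of the aryl pivalate (transesterification) should free the 5'-OH, while the 7-phenoxide formed first lowers the electrophilicity of the pyranone and the prenyl and chromene groups are inert.

**Compound list**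

1 | 2,4,6-trihydroxyacetophenone | CC(=O)c1c(O)cc(O)cc1O | starting material
2 | 1-[2,6-dihydroxy-4-(methoxymethoxy)phenyl]ethan-1-one | CC(=O)c1c(O)cc(OCOC)cc1O | intermediate
3 | ethyl 2-bromo-2-methylpropanoate | CCOC(=O)C(C)(C)Br | starting material
4 | ethyl 2-[2-acetyl-3-hydroxy-5-(methoxymethoxy)phenoxy]-2-methylpropanoate | CCOC(=O)C(C)(C)Oc1cc(OCOC)cc(O)c1C(C)=O | intermediate
5 | 2-[2-acetyl-3-hydroxy-5-(methoxymethoxy)phenoxy]-2-methylpropanoic acid | CC(=O)c1c(O)cc(OCOC)cc1OC(C)(C)C(=O)O | intermediate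
6 | 4,4,5,5-tetramethyl-2-vinyl-1,3,2-dioxaborolane | C=CB1OC(C)(C)C(C)(C)O1 | starting material
7 | 1,3-dioxoisoindolin-2-yl 2-[2-acetyl-3-hydroxy-5-(methoxymethoxy)phenoxy]-2-methylpropanoate | CC(=O)c1c(O)cc(OCOC)cc1OC(C)(C)C(=O)ON1C(=O)c2ccccc2C1=O | intermediate (not isolated)
8 | rac-1-[7-hydroxy-5-(methoxymethoxy)-2,2-dimethyl-4-(4,4,5,5-tetramethyl-1,3,2-dioxaborolan-2-yl)-3,4-dihydro-2H-chromen-8-yl]ethan-1-one | CC(=O)c1c(O)cc(OCOC)c2C(B3OC(C)(C)C(C)(C)O3)CC(C)(C)Oc12 | intermediate
9 | 1-[7-hydroxy-5-(methoxymethoxy)-2,2-dimethyl-3,4-dihydro-2H-chromen-8-yl]ethan-1-one | CC(=O)c1c(O)cc(OCOC)c2CCC(C)(C)Oc12 | intermediate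
10 | (E)-3-(dimethylamino)-1-[7-hydroxy-5-(methoxymethoxy)-2,2-dimethyl-3,4-dihydro-2H-chromen-8-yl]prop-2-en-1-one | CN(C)/C=C/C(=O)c1c(O)cc(OCOC)c2CCC(C)(C)Oc12 | intermediate
11 | 9-iodo-5-(methoxymethoxy)-2,2-dimethyl-3,4-dihydro-2H,10H-pyrano[2,3-f]chromen-10-one | O=c1c(I)coc2cc(OCOC)c3CCC(C)(C)Oc3c12 | intermediate
12 | 5-bromo-2,4-dihydroxybenzaldehyde | O=Cc1cc(Br)c(O)cc1O | starting material
13 | 5-bromo-2-hydroxy-4-(methoxymethoxy)benzaldehyde | O=Cc1cc(Br)c(OCOC)cc1O | intermediate
14 | 3-chloro-3-methylbut-1-yne | CC(C)(Cl)C#C | starting material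
15 | 5-bromo-4-(methoxymethoxy)-2-[(2-methylbut-3-yn-2-yl)oxy]benzaldehyde | O=Cc1cc(Br)c(OCOC)cc1OC(C)(C)C#C | intermediate
16 | 5-bromo-4-(methoxymethoxy)-2-[(2-methylbut-3-yn-2-yl)oxy]phenyl formate | O=COc1cc(Br)c(OCOC)cc1OC(C)(C)C#C | intermediate (not isolated)
17 | 5-bromo-4-(methoxymethoxy)-2-[(2-methylbut-3-yn-2-yl)oxy]phenol | Oc1cc(Br)c(OCOC)cc1OC(C)(C)C#C | intermediate
18 | 5-bromo-4-(methoxymethoxy)-2-[(2-methylbut-3-yn-2-yl)oxy]phenyl 2,2-dimethylpropanoate | CC(C)(C)C(=O)Oc1cc(Br)c(OCOC)cc1OC(C)(C)C#C | intermediate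
19 | 6-bromo-5-(methoxymethoxy)-2,2-dimethyl-2H-chromen-8-yl 2,2-dimethylpropanoate | CC1(C)C=Cc2c(OCOC)c(Br)cc(OC(=O)C(C)(C)C)c2O1 | intermediate
20 | 5-(methoxymethoxy)-2,2-dimethyl-6-(4,4,5,5-tetramethyl-1,3,2-dioxaborolan-2-yl)-2H-chromen-8-yl 2,2-dimethylpropanoate | CC1(C)C=Cc2c(OCOC)c(B3OC(C)(C)C(C)(C)O3)cc(OC(=O)C(C)(C)C)c2O1 | intermediate (not isolated)
21 | 5-(methoxymethoxy)-6-[5-(methoxymethoxy)-2,2-dimethyl-10-oxo-3,4-dihydro-2H,10H-pyrano[2,3-f]chromen-9-yl]-2,2-dimethyl-2H-chromen-8-yl 2,2-dimethylpropanoate | O=c1c(-c2cc(OC(=O)C(C)(C)C)c3OC(C)(C)C=Cc3c2OCOC)coc2cc(OCOC)c3CCC(C)(C)Oc3c12 | intermediate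
22 | 6-[5-hydroxy-2,2-dimethyl-10-oxo-3,4-dihydro-2H,10H-pyrano[2,3-f]chromen-9-yl]-5-hydroxy-2,2-dimethyl-2H-chromen-8-yl 2,2-dimethylpropanoate | O=c1c(-c2cc(OC(=O)C(C)(C)C)c3OC(C)(C)C=Cc3c2O)coc2cc(O)c3CCC(C)(C)Oc3c12 | intermediate
23 | coumaronochromone, 7-OH, 5'-O-pivalate, dihydropyran on O5/C6, 2,2-dimethylpyran on C3'/O4' | O=c1c2c(oc3cc(O)c4CCC(C)(C)Oc4c13)oc1c3C=CC(C)(C)Oc3c(OC(=O)C(C)(C)C)cc21 | intermediate
24 | tert-butyl 2-methylbut-3-en-2-yl carbonate | C=CC(C)(C)OC(=O)OC(C)(C)C | starting material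
25 | 7-O-(2-methylbut-3-en-2-yl) ether of 23 | O=c1c2c(oc3cc(OC(C)(C)C=C)c4CCC(C)(C)Oc4c13)oc1c3C=CC(C)(C)Oc3c(OC(=O)C(C)(C)C)cc21 | intermediate
26 | 8-(3-methylbut-2-en-1-yl) coumaronochromone, 7-OH, 5'-O-pivalate | O=c1c2c(oc3c(CC=C(C)C)c(O)c4CCC(C)(C)Oc4c13)oc1c3C=CC(C)(C)Oc3c(OC(=O)C(C)(C)C)cc21 | intermediate
27 | CNP0081330.0 | CC(C)=CCc1c(O)c2c(c3c(=O)c4c(oc13)oc1c3c(c(O)cc14)OC(C)(C)C=C3)OC(C)(C)CC2 | target

**Step count and risks**

Total steps: 18. Longest linear sequence: 13 steps (steps 1–7 and 13–18).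

Steps most likely to fail:

1. Step 4 (proposed new method). The α-boryl radical may be quenched by hydrogen-atom transfer or add to a second vinyl boronate faster than it closes onto the ring, giving hydroalkylation or oligomers instead of annulation. Fallback with known chemistry, setting out from 2 and returning at 9: condensation of 2 with 3-methylbut-2-enal (ethylenediammonium diacetate, toluene, reflux) followed by oxa-6π electrocyclisation through the free ortho hydroxyl (the 4-oxygen is blocked as the MOM ether) should give 1-[7-hydroxy-5-(methoxymethoxy)-2,2-dimethyl-2H-chromen-8-yl]ethan-1-one F1. Hydrogenation of its ring alkene (H2, Pd/C, EtOAc) gives 9.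

2. Step 15. Over-oxidation may compete with ring closure: hydride abstraction at the benzylic CH2 of the ring A dihydropyran next to the free 7-OH, or oxidation of the ring B phenol. Fallback without an oxidant, setting out from 9 and returning at 23:
   - Deprotonation of 9 (t-BuOK, THF), addition to CS2 and double S-methylation (MeI) should give 1-[7-hydroxy-5-(methoxymethoxy)-2,2-dimethyl-3,4-dihydro-2H-chromen-8-yl]-3,3-bis(methylsulfanyl)prop-2-en-1-one F3.
   - Heating F3 (toluene, reflux) closes the pyranone by addition–elimination with loss of methanethiol to 5-(methoxymethoxy)-2,2-dimethyl-8-(methylsulfanyl)-3,4-dihydro-2H,10H-pyrano[2,3-f]chromen-10-one F4.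
   - Iodination at C3 (I2, (NH4)2Ce(NO3)6, MeCN) gives 9-iodo-5-(methoxymethoxy)-2,2-dimethyl-8-(methylsulfanyl)-3,4-dihydro-2H,10H-pyrano[2,3-f]chromen-10-one F5.
   - Suzuki–Miyaura coupling with boronate 20 (made from 19 as in step 13) gives the 2-(methylsulfanyl)isoflavone with 7-OMOM, 2'-OMOM and 5'-OPiv F6.
   - HCl/MeOH frees both phenols to the 2-(methylsulfanyl)-7,2'-dihydroxyisoflavone 5'-pivalate F7.
   - K2CO3 in DMF at 80 °C lets the 2'-oxygen displace methanethiolate at C2 to give 23.

3. Step 5. Protonolysis of the C–B bond may be slow because the electron-rich, doubly ortho-substituted benzylic carbon resists the build-up of negative charge, more so once the phenol is deprotonated. Fallback, setting out from 8 and returning at 9: oxidation of the C–B bond (NaBO3·4H2O, THF/H2O) should give rac-1-[4,7-dihydroxy-5-(methoxymethoxy)-2,2-dimethyl-3,4-dihydro-2H-chromen-8-yl]ethan-1-one F2. Hydrogenolysis of its electron-rich benzylic alcohol (H2, Pd/C, EtOAc, trace AcOH) gives 9.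

**Further compounds**

F1 | step 4 | 1-[7-hydroxy-5-(methoxymethoxy)-2,2-dimethyl-2H-chromen-8-yl]ethan-1-one | CC(=O)c1c(O)cc(OCOC)c2C=CC(C)(C)Oc12
F2 | step 5 | rac-1-[4,7-dihydroxy-5-(methoxymethoxy)-2,2-dimethyl-3,4-dihydro-2H-chromen-8-yl]ethan-1-one | CC(=O)c1c(O)cc(OCOC)c2C(O)CC(C)(C)Oc12
F3 | step 15 | 1-[7-hydroxy-5-(methoxymethoxy)-2,2-dimethyl-3,4-dihydro-2H-chromen-8-yl]-3,3-bis(methylsulfanyl)prop-2-en-1-one | CSC(SC)=CC(=O)c1c(O)cc(OCOC)c2CCC(C)(C)Oc12
F4 | step 15 | 5-(methoxymethoxy)-2,2-dimethyl-8-(methylsulfanyl)-3,4-dihydro-2H,10H-pyrano[2,3-f]chromen-10-one | CSc1cc(=O)c2c(o1)cc(OCOC)c1CCC(C)(C)Oc12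
F5 | step 15 | 9-iodo-5-(methoxymethoxy)-2,2-dimethyl-8-(methylsulfanyl)-3,4-dihydro-2H,10H-pyrano[2,3-f]chromen-10-one | CSc1oc2cc(OCOC)c3CCC(C)(C)Oc3c2c(=O)c1I
F6 | step 15 | 5-(methoxymethoxy)-6-[5-(methoxymethoxy)-2,2-dimethyl-8-(methylsulfanyl)-10-oxo-3,4-dihydro-2H,10H-pyrano[2,3-f]chromen-9-yl]-2,2-dimethyl-2H-chromen-8-yl 2,2-dimethylpropanoate | CSc1oc2cc(OCOC)c3CCC(C)(C)Oc3c2c(=O)c1-c1cc(OC(=O)C(C)(C)C)c2OC(C)(C)C=Cc2c1OCOC
F7 | step 15 | 5-hydroxy-6-[5-hydroxy-2,2-dimethyl-8-(methylsulfanyl)-10-oxo-3,4-dihydro-2H,10H-pyrano[2,3-f]chromen-9-yl]-2,2-dimethyl-2H-chromen-8-yl 2,2-dimethylpropanoate | CSc1oc2cc(O)c3CCC(C)(C)Oc3c2c(=O)c1-c1cc(OC(=O)C(C)(C)C)c2OC(C)(C)C=Cc2c1O
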